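**Retrosynthetic overview**
- The target comes from its ring-A methyl ether. The two ring-A bromines are placed ortho to a temporary amino group (from a nitro group), which is then removed by diazotisation and reduction.
- Key disconnection: ring A, as a 2-aryloxy-4-nitrophenol, is cut across C2–C3 and C5–C6 into an aryloxyacetone and sodium nitromalonaldehyde. Forward, an intermolecular aldol condensation joins the two pieces and a second, intramolecular one closes and aromatises the ring.
- The aryloxyacetone comes from chloroacetone and the ring-B/C phenol. That phenol comes from 4,5,6-tribromoguaiacol (from guaiacol) and 4-bromo-1-fluoro-2-nitrobenzene by SNAr, then NO2 → NH2 → I.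
- Ring order: rings B and C are bought as benzenes and joined first; ring A is the only ring that is built, and it is built last.

Assumption: the target has no stereocentre or stable stereoaxis, so no enantiomer question arises and no stereodescriptors are needed.

**Route**

Step 1
Reactants: 1 guaiacol (2-methoxyphenol)
Product: 2 2,3,4-tribromo-6-methoxyphenol (4,5,6-tribromoguaiacol)
Conditions: Br2 (3.2 equiv), AcOH, rt → 60 °C
Reagents that add atoms: bromine, BrBr
Why: Electrophilic aromatic bromination; the free OH sends bromine to its para and ortho positions and the OMe to its para position, so only the position ortho to OMe stays free.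

Step 2
Reactants: 2 2,3,4-tribromo-6-methoxyphenol; 3 4-bromo-1-fluoro-2-nitrobenzene
Product: 4 1,2,3-tribromo-4-(4-bromo-2-nitrophenoxy)-5-methoxybenzene
Conditions: K2CO3, DMF, 80 °C
Reagents that add atoms: none
Why: SNAr; the ortho-nitro group activates the C–F bond towards the acidic, hindered phenoxide, and aryl bromides are inert without a metal catalyst.

Step 3
Reactants: 4 1,2,3-tribromo-4-(4-bromo-2-nitrophenoxy)-5-methoxybenzene
Product: 5 5-bromo-2-(2,3,4-tribromo-6-methoxyphenoxy)aniline
Conditions: Fe powder, AcOH/EtOH, 70 °C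
Reagents that add atoms: none
Why: Béchamp-type dissolving-metal nitro reduction, which leaves aryl bromides and ethers untouched.

Step 4
Reactants: 5 5-bromo-2-(2,3,4-tribromo-6-methoxyphenoxy)aniline
Product: 7 1,2,3-tribromo-4-(4-bromo-2-iodophenoxy)-5-methoxybenzene, via diazonium hydrogensulfate 6 (not isolated)
Conditions: NaNO2, H2SO4, MeCN/H2O, 0 °C; then KI (aq), 0 °C → rt
Reagents that add atoms: sodium nitrite, O=N[O-].[Na+]; sulfuric acid (counter-ion of 6), OS(=O)(=O)O; potassium iodide, [K+].[I-]
Why: Diazotisation followed by Sandmeyer-type iodination, which needs no copper; both positions ortho to the ether oxygen on ring B are substituted, so Pschorr closure to a dibenzofuran is blocked.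

Step 5
Reactants: 7 1,2,3-tribromo-4-(4-bromo-2-iodophenoxy)-5-methoxybenzene
Product: 8 3,4,5-tribromo-2-(4-bromo-2-iodophenoxy)phenol
Conditions: BBr3, CH2Cl2, −78 °C → rt; then H2O
Reagents that add atoms: none
Why: Lewis-acid O-demethylation; BBr3 cleaves the aryl methyl ether by SN2 at methyl, while the diaryl ether has no sp3 carbon to attack.

Step 6
Reactants: 8 3,4,5-tribromo-2-(4-bromo-2-iodophenoxy)phenol; 9 chloroacetone
Product: 10 1-[3,4,5-tribromo-2-(4-bromo-2-iodophenoxy)phenoxy]propan-2-one
Conditions: K2CO3, KI (cat.), acetone, reflux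
Reagents that add atoms: none
Why: Williamson ether synthesis (SN2) on a very reactive α-haloketone, with Finkelstein activation by iodide.

Step 7
Reactants: 11 mucobromic acid ((Z)-2,3-dibromo-4-oxobut-2-enoic acid)
Product: 12 sodium nitromalonaldehyde monohydrate (sodium 2-nitro-3-oxoprop-1-en-1-olate hydrate)
Conditions: NaNO2 (3.7 equiv), H2O/EtOH, 54 °C; then 0–5 °C, recrystallise from aq. EtOH (impact-sensitive when dry; handle moist, behind a shield)
Reagents that add atoms: sodium nitrite, O=N[O-].[Na+]; water, O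
Why: Classical degradation of mucobromic acid: nitrite replaces a bromide, the other vinylic bromide is hydrolysed and the carboxyl group is lost as CO2, and the stabilised salt crystallises on cooling.

Step 8
Reactants: 10 1-[3,4,5-tribromo-2-(4-bromo-2-iodophenoxy)phenoxy]propan-2-one; 12 sodium nitromalonaldehyde monohydrate
Product: 14 4-nitro-2-[3,4,5-tribromo-2-(4-bromo-2-iodophenoxy)phenoxy]phenol, via open-chain sodium nitrodienolate 13 (not isolated)
Conditions: 12 (1.2 equiv), NaOH (1.5 equiv), EtOH/THF/H2O, rt, 3–5 d; then aq. HCl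
Reagents that add atoms: none
Why: Double aldol condensation ([3+3] benzannulation of the nitromalonaldehyde type, long known for acetone and benzyl methyl ketones): the enolate at the aryloxy-bearing CH2 adds intermolecularly to one formyl group (new C2–C3 bond), the methyl group then closes onto the second formyl group, and two dehydrations give the nitrophenolate as the thermodynamic sink; no stereocentre is formed.

Step 9
Reactants: 14 4-nitro-2-[3,4,5-tribromo-2-(4-bromo-2-iodophenoxy)phenoxy]phenol
Product: 15 1,2,3-tribromo-4-(4-bromo-2-iodophenoxy)-5-(2-methoxy-5-nitrophenoxy)benzene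
Conditions: MeI, K2CO3, DMF, rt
Reagents that add atoms: iodomethane, CI
Why: Williamson O-methylation of an acidic nitrophenol; the ether keeps the later aminophenol from oxidising to a quinone imine.

Step 10
Reactants: 15 1,2,3-tribromo-4-(4-bromo-2-iodophenoxy)-5-(2-methoxy-5-nitrophenoxy)benzene
Product: 16 4-methoxy-3-[3,4,5-tribromo-2-(4-bromo-2-iodophenoxy)phenoxy]aniline
Conditions: Fe powder, AcOH/EtOH, 70 °C
Reagents that add atoms: none
Why: Béchamp-type nitro reduction, which tolerates the aryl iodide and bromides where hydrogenation would not.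

Step 11
Reactants: 16 4-methoxy-3-[3,4,5-tribromo-2-(4-bromo-2-iodophenoxy)phenoxy]aniline
Product: 17 2,6-dibromo-4-methoxy-3-[3,4,5-tribromo-2-(4-bromo-2-iodophenoxy)phenoxy]aniline
Conditions: NBS (2.05 equiv), MeCN, 0 °C → rt
Reagents that add atoms: N-bromosuccinimide, O=C1CCC(=O)N1Br
Why: Electrophilic aromatic bromination directed by the free NH2 to its two ortho positions, which are also ortho and para to the aryloxy oxygen; the remaining ring-A CH is meta to both donors, and rings B and C are halogen-deactivated.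

Step 12
Reactants: 17 2,6-dibromo-4-methoxy-3-[3,4,5-tribromo-2-(4-bromo-2-iodophenoxy)phenoxy]aniline
Product: 19 1,2,3-tribromo-4-(4-bromo-2-iodophenoxy)-5-(2,4-dibromo-6-methoxyphenoxy)benzene, via diazonium hydrogensulfate 18 (not isolated)
Conditions: NaNO2, conc. H2SO4/AcOH, 0–10 °C; then 50% aq. H3PO2, 0 °C → rt
Reagents that add atoms: sodium nitrite, O=N[O-].[Na+]; sulfuric acid (counter-ion of 18), OS(=O)(=O)O
Why: Diazotisation with nitrosylsulfuric acid and hydrodediazoniation by hypophosphorous acid (reductive deamination), the classical way to remove an amino group from a 2,6-dibromoaniline; the aryloxy group is meta to N2+, so no cyclisation is possible.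

Step 13
Reactants: 19 1,2,3-tribromo-4-(4-bromo-2-iodophenoxy)-5-(2,4-dibromo-6-methoxyphenoxy)benzene
Product: 20 bromoiesol B, 3,5-dibromo-2-[3,4,5-tribromo-2-(4-bromo-2-iodophenoxy)phenoxy]phenol
Conditions: BBr3, CH2Cl2, −78 °C → rt; then H2O
Reagents that add atoms: none
Why: BBr3 O-demethylation, which cleaves only the methyl ether and leaves both diaryl ethers and all C–halogen bonds intact.

**Compound list**
1 | guaiacol (2-methoxyphenol) | COc1ccccc1O | starting material
2 | 2,3,4-tribromo-6-methoxyphenol | COc1cc(Br)c(Br)c(Br)c1O | intermediate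
3 | 4-bromo-1-fluoro-2-nitrobenzene | O=[N+]([O-])c1cc(Br)ccc1F | starting material
4 | 1,2,3-tribromo-4-(4-bromo-2-nitrophenoxy)-5-methoxybenzene | COc1cc(Br)c(Br)c(Br)c1Oc1ccc(Br)cc1[N+](=O)[O-] | intermediate
5 | 5-bromo-2-(2,3,4-tribromo-6-methoxyphenoxy)aniline | COc1cc(Br)c(Br)c(Br)c1Oc1ccc(Br)cc1N | intermediate
6 | 5-bromo-2-(2,3,4-tribromo-6-methoxyphenoxy)benzenediazonium hydrogensulfate | COc1cc(Br)c(Br)c(Br)c1Oc1ccc(Br)cc1[N+]#N.OS(=O)(=O)[O-] | intermediate
7 | 1,2,3-tribromo-4-(4-bromo-2-iodophenoxy)-5-methoxybenzene | COc1cc(Br)c(Br)c(Br)c1Oc1ccc(Br)cc1I | intermediate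
8 | 3,4,5-tribromo-2-(4-bromo-2-iodophenoxy)phenol | Oc1cc(Br)c(Br)c(Br)c1Oc1ccc(Br)cc1I | intermediate
9 | chloroacetone | CC(=O)CCl | starting material
10 | 1-[3,4,5-tribromo-2-(4-bromo-2-iodophenoxy)phenoxy]propan-2-one | CC(=O)COc1cc(Br)c(Br)c(Br)c1Oc1ccc(Br)cc1I | intermediate
11 | mucobromic acid, (Z)-2,3-dibromo-4-oxobut-2-enoic acid (solid exists as the cyclic lactol) | OC(=O)/C(Br)=C(/Br)C=O | starting material
12 | sodium nitromalonaldehyde monohydrate | O=CC(=C[O-])[N+](=O)[O-].[Na+].O | intermediate
13 | sodium 2-nitro-5-oxo-4-[3,4,5-tribromo-2-(4-bromo-2-iodophenoxy)phenoxy]hexa-1,3-dien-1-olate (double-bond geometry not fixed, delocalised anion) | CC(=O)C(Oc1cc(Br)c(Br)c(Br)c1Oc1ccc(Br)cc1I)=CC(=C[O-])[N+](=O)[O-].[Na+] | intermediate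
14 | 4-nitro-2-[3,4,5-tribromo-2-(4-bromo-2-iodophenoxy)phenoxy]phenol | Oc1ccc(cc1Oc1cc(Br)c(Br)c(Br)c1Oc1ccc(Br)cc1I)[N+](=O)[O-] | intermediate
15 | 1,2,3-tribromo-4-(4-bromo-2-iodophenoxy)-5-(2-methoxy-5-nitrophenoxy)benzene | COc1ccc(cc1Oc1cc(Br)c(Br)c(Br)c1Oc1ccc(Br)cc1I)[N+](=O)[O-] | intermediate
16 | 4-methoxy-3-[3,4,5-tribromo-2-(4-bromo-2-iodophenoxy)phenoxy]aniline | COc1ccc(N)cc1Oc1cc(Br)c(Br)c(Br)c1Oc1ccc(Br)cc1I | intermediate
17 | 2,6-dibromo-4-methoxy-3-[3,4,5-tribromo-2-(4-bromo-2-iodophenoxy)phenoxy]aniline | COc1cc(Br)c(N)c(Br)c1Oc1cc(Br)c(Br)c(Br)c1Oc1ccc(Br)cc1I | intermediate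
18 | 2,6-dibromo-4-methoxy-3-[3,4,5-tribromo-2-(4-bromo-2-iodophenoxy)phenoxy]benzenediazonium hydrogensulfate | COc1cc(Br)c([N+]#N)c(Br)c1Oc1cc(Br)c(Br)c(Br)c1Oc1ccc(Br)cc1I.OS(=O)(=O)[O-] | intermediate
19 | 1,2,3-tribromo-4-(4-bromo-2-iodophenoxy)-5-(2,4-dibromo-6-methoxyphenoxy)benzene | COc1cc(Br)cc(Br)c1Oc1cc(Br)c(Br)c(Br)c1Oc1ccc(Br)cc1I | intermediate
20 | bromoiesol B, 3,5-dibromo-2-[3,4,5-tribromo-2-(4-bromo-2-iodophenoxy)phenoxy]phenol | Oc1cc(Br)cc(Br)c1Oc1cc(Br)c(Br)c(Br)c1Oc1ccc(Br)cc1I | target

**Step count**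
Total steps: 13. Longest linear sequence: 12 steps (1 → 2 → 4 → 5 → 7 → 8 → 10 → 14 → 15 → 16 → 17 → 19 → 20); step 7 is a one-step side branch.

**Three steps most likely to fail**

Step 8 (aldol benzannulation). The ketone is large and lipophilic, the nitromalonaldehyde anion is a weak electrophile, and hydroxide may slowly cleave the α-aryloxy ketone back to 8. The fallback sets out from phenol 8 and forms ring A's ether bond by coupling instead of ring construction. Heating 8 with commercial 3,5-dibromo-2-fluorobenzaldehyde and K2CO3 in DMF at about 100 °C (SNAr ortho to the formyl group) gives 3,5-dibromo-2-[3,4,5-tribromo-2-(4-bromo-2-iodophenoxy)phenoxy]benzaldehyde F4. Baeyer–Villiger oxidation with mCPBA in CH2Cl2 converts it into 3,5-dibromo-2-[3,4,5-tribromo-2-(4-bromo-2-iodophenoxy)phenoxy]phenyl formate F5, and mild hydrolysis (KOH, aq. THF, then acid) comes back to the route at the target 20, so steps 9–13 are not needed on this path.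

Step 1 (threefold bromination). The third bromine could enter ortho instead of para to OMe, or a fourth could add, giving mixtures that are hard to separate. The fallback sets out from guaiacol 1 and fixes the bromine para to OMe first. Acetylation (Ac2O, pyridine) gives 2-methoxyphenyl acetate F1, in which the acetoxy group no longer dominates. Bromination (Br2, cat. Fe, or NBS in MeCN) then goes para to OMe to give 5-bromo-2-methoxyphenyl acetate F2. Hydrolysis (NaOH, aq. THF, then acid) gives 5-bromo-2-methoxyphenol F3. Two equivalents of Br2 in AcOH then place the remaining bromines para and ortho to the free OH, the only positions it activates, and the sequence comes back at 2.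

Step 12 (reductive deamination). The hindered, weakly basic dibromoaniline may diazotise incompletely, and the radical chain with H3PO2 can give phenol or biaryl by-products. The fallback sets out from 17 and removes nitrogen through the arylhydrazine instead of by direct hydride transfer. Compound 17 is diazotised to 18 as before and the cold solution is reduced with SnCl2 in HCl to [2,6-dibromo-4-methoxy-3-[3,4,5-tribromo-2-(4-bromo-2-iodophenoxy)phenoxy]phenyl]hydrazine F6, isolated as its hydrochloride. Oxidation with hot aqueous CuSO4 passes through the aryldiazene, which loses N2, and comes back to the route at 19.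

**Further compounds**
F1 | step 1 | 2-methoxyphenyl acetate | COc1ccccc1OC(C)=O
F2 | step 1 | 5-bromo-2-methoxyphenyl acetate | COc1ccc(Br)cc1OC(C)=O
F3 | step 1 | 5-bromo-2-methoxyphenol | COc1ccc(Br)cc1O
F4 | step 8 | 3,5-dibromo-2-[3,4,5-tribromo-2-(4-bromo-2-iodophenoxy)phenoxy]benzaldehyde | O=Cc1cc(Br)cc(Br)c1Oc1cc(Br)c(Br)c(Br)c1Oc1ccc(Br)cc1I
F5 | step 8 | 3,5-dibromo-2-[3,4,5-tribromo-2-(4-bromo-2-iodophenoxy)phenoxy]phenyl formate | O=COc1cc(Br)cc(Br)c1Oc1cc(Br)c(Br)c(Br)c1Oc1ccc(Br)cc1I
F6 | step 12 | [2,6-dibromo-4-methoxy-3-[3,4,5-tribromo-2-(4-bromo-2-iodophenoxy)phenoxy]phenyl]hydrazine | COc1cc(Br)c(NN)c(Br)c1Oc1cc(Br)c(Br)c(Br)c1Oc1ccc(Br)cc1I
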